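(All runs come from a simulation for an exercise; the scatter is artificial.)

I read these flasks at 72 h. It comes later than the last earlier reading at 48.0 h, and the maple run already stands at 39%, 40% and 39% of target from 20.0 h on, with 1% of starting material left at the end.

the same everywhere: starting material 0.050 M; enzyme 22 µM
- maple: added ligand 3.9 µM; run made earlier
- alder: added ligand 420 µM; run made earlier
- spring: added ligand 6.0 µM; time 3.0 d
- summer: added ligand 20 µM; time 3.0 d
- winter: added ligand 60 µM; time 3.0 d
- midnight: added ligand 150 µM; time 3.0 d
- dusk: added ligand 500 µM; time 3.0 d

| run | time / h | target / % | starting material / % |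
|---|---|---|---|
| maple | 6.00 | 33 | 6 |
| maple | 20.0 | 39 | 1 |
| maple | 30.0 | 40 | 1 |
| maple | 48.0 | 39 | 1 |
| alder | 12.0 | 6 | 8 |
| alder | 25.0 | 7 | 4 |
| alder | 40.0 | 6 | 1 |
| alder | 48.0 | 9 | 0 |

(readings scatter by 1.5 percentage points)

- the earlier runs were read with a standard deviation of 1.5 percentage points
- "hardly changes" means that all values lie within two and a half points (for a concentration: within two and a half percent of the largest)

- amount of target at the end, in percent of the starting material charged for spring, summer, winter, midnight, dusk, in this order
- how that number moves from the first to the last of them (rises all the way / hardly changes / rises, then falls / falls all the way / falls, then rises)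

Starting material stands at 0.050 M and enzyme at 22 µM in the new flasks as in both runs, so an error in either drops out of the comparison. That leaves the added ligand.

I take the split, target over the rest of the charge, as the selectivity factor of a flask. Maple's plateau reads 0.648, and alder's last two readings give 0.0811.

I assume, and two runs cannot test it, that the split equals a ligand-free split divided by 1 plus the ligand charge over a crossing charge. The crossing charge, the ligand charge at which the ligand term equals that 1, then reads 55.6 µM, and the ligand-free split reads 0.694.

The crossing charge is the number to know well, and it is soft. Alder's readings of target carry a scatter of 1.5 percentage points, and its last reading taken by itself, 9%, moves the crossing charge to 71.0 µM.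

My own reckoning gives spring 38.5%, summer 33.8% and dusk 6.49%, a yield that falls from first to last.

The forecast differs: 52%, 78%, 58%, 20%, 7%, so rises, then falls, with “a maximum near stoichiometry”.

The flask gives 38.8%, 35.7%, 28.0%, 18.2%, 7.51%: falls all the way.

    starting material + enzyme → target + enzyme, rate k1*[starting material]*[enzyme]/(1 + ([starting material]/Km1) + ([starting material]/Ksi1)^2) (0.0529 M, 49.3 mM, k = 14800 M⁻¹ h⁻¹)
    2 starting material → homo dimer (k = 7.75 M⁻¹ h⁻¹)
    enzyme + added ligand ⇌ idle complex (K = 36000 M⁻¹, k = 17200 M⁻¹ h⁻¹)

Summer, at 35.7% of target against the forecast's 78%, holds 64.3% of the starting material charged as homo dimer at 3.00 d. Midnight's ligand charge is 2.70 crossing charges, which by my assumed rule puts the split at 0.188 and the target at 15.8%, and the midnight flask holds 18.2%.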